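**Retrosynthetic overview**
1. Target 8 ⇒ 7: one global Lewis-acid deprotection (six benzyl groups, two acetonides) at the very end.
2. 7 ⇒ two molecules of racemic 6: the 5,5′ biaryl bond is made by oxidative ortho–ortho phenol coupling; the racemate supplies the (1R,2S) and the (1S,2R) half, and a chiral vanadium catalyst sets the axis.
3. 6 ⇒ 5 ⇒ 3: only the 6-OH is left free (CO2H and 7-OH benzylated, pendant catechol as acetonide), so C5 is the single coupling site.
4. 3 ⇒ two molecules of caffeic acid 1: a protecting-group-free oxidative 8–8′ coupling and quinone-methide cyclisation builds each 1-aryl-1,2-dihydronaphthalene with its trans C1/C2 centres in one operation.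
5. Ring order: both dihydronaphthalene rings are formed first (step 1, one per monomer); the monomers are joined afterwards, and no ring is formed at the biaryl stage.

Assumption: the SMILES fixes the four stereocentres (one (1R,2S) half, one (1S,2R) half) but not the BINOL-like, configurationally stable 5,5′ axis, which is then the only element making the molecule chiral; the route delivers this heterochiral compound as one atropisomer, taken as (aS) (the mirror-image catalyst gives (aR)).

**Route**

Step 1
Reactants: 1 caffeic acid (two molecules)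
Product: 3 rac-(1R,2S)-1-(3,4-dihydroxyphenyl)-6,7-dihydroxy-1,2-dihydronaphthalene-2,3-dicarboxylic acid (trans; rac-epiphyllic acid), via bis(quinone methide) 2 (not isolated)
Conditions: NaIO4 (0.45 equiv), acetone/H2O 1:3, 0 °C, 30 min, Ar; EtOAc extraction, RP-18 chromatography (unreacted 1 recovered)
Reagents that add atoms: none
Why: Periodate oxidises the catechol to the caffeoyl o-quinone/semiquinone, C8–C8′ coupling with a second caffeic acid gives bis(quinone methide) 2, one half re-aromatises by loss of H8 and its ring then closes para to the 3-OH onto C7′ of the other quinone methide (oxidative 8–8′ dimerisation / intramolecular quinone-methide Friedel–Crafts cyclisation, the thomasidioic-acid-type reaction), placing aryl and CO2H trans and giving both enantiomers, which the heterochiral target needs.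

Step 2
Reactants: 3 rac-epiphyllic acid
Product: 5 dibenzyl rac-(1R,2S)-7-(benzyloxy)-1-(3,4-dihydroxyphenyl)-6-hydroxy-1,2-dihydronaphthalene-2,3-dicarboxylate, via dibenzyl ester 4 (not isolated)
Conditions: BnBr (3.1 equiv), KHCO3 (3.3 equiv), KI (cat.), DMF, Ar, rt (carboxyl groups) then 55 °C (7-OH)
Reagents that add atoms: benzyl bromide, BrCc1ccccc1
Why: Bicarbonate-controlled O-alkylation (Williamson type): the two carboxylates react first, then only the most acidic phenol is ionised and benzylated, namely the 7-OH para to the conjugated acrylate (a vinylogous acid, as in the selective 4-O-alkylation of 3,4-dihydroxybenzaldehyde), leaving the 6-OH and the pendant catechol free and the stereocentres untouched.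

Step 3
Reactants: 5 tribenzyl compound
Product: 6 dibenzyl rac-(1R,2S)-7-(benzyloxy)-1-(2,2-dimethyl-1,3-benzodioxol-5-yl)-6-hydroxy-1,2-dihydronaphthalene-2,3-dicarboxylate
Conditions: Me2C(OMe)2 (5 equiv), TsOH·H2O (5 mol %), benzene, reflux through 4 Å molecular sieves
Reagents that add atoms: 2,2-dimethoxypropane, COC(C)(C)OC
Why: Acid-catalysed transketalisation closes the five-membered isopropylidene ketal only on the pendant catechol, because the lone 6-OH (its neighbour is now OBn) cannot form a cyclic ketal and therefore stays free.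

Step 4
Reactants: 6 racemic acetonide (two molecules, one of each enantiomer)
Product: 7 tetrabenzyl (aS,1R,2S,1′S,2′R)-7,7′-bis(benzyloxy)-1,1′-bis(2,2-dimethyl-1,3-benzodioxol-5-yl)-6,6′-dihydroxy-1,1′,2,2′-tetrahydro-[5,5′-binaphthalene]-2,2′,3,3′-tetracarboxylate
Conditions: VO(OMe)(L) (20 mol %; L = N-(3-tert-butyl-5-nitrosalicylidene)-tert-leucinate, as the enantiomer that gives the axis of 7), O2 (1 atm), AcOH (5 equiv), PhCl, 0 °C → rt; silica, then preparative HPLC to remove the two homochiral dimers
Reagents that add atoms: none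
Why: Proposed new method: catalyst-controlled atroposelective oxidative phenol coupling applied to a racemate — the phenol binds to pentavalent vanadium, inner-sphere electron transfer gives a vanadium-bound phenoxyl radical whose only open spin-bearing carbon is C5 (C7 carries OBn, C8a is the substituted ring-fusion carbon), two such units join C5–C5′ and tautomerise while O2 re-oxidises tetravalent vanadium, the remote C1/C2 centres do not steer the pairing so the (1R,2S)+(1S,2R) cross pair is statistically half of the dimer (2:1:1), and its axis is set by the chiral Schiff-base ligand; closest known reactions are the vanadium-catalysed enantioselective oxidative coupling of 2-naphthols and of 2,3,5-trisubstituted phenols, and the copper/amine coupling of 4-O-benzyl gallates to hexahydroxydiphenoates.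

Step 5
Reactants: 7 protected heterochiral dimer
Product: 8 (aS,1R,2S,1′S,2′R)-1,1′-bis(3,4-dihydroxyphenyl)-6,6′,7,7′-tetrahydroxy-1,1′,2,2′-tetrahydro-[5,5′-binaphthalene]-2,2′,3,3′-tetracarboxylic acid (target CNP0242074.1)
Conditions: BBr3 (20 equiv), C6HMe5 (12 equiv), CH2Cl2, −78 → 0 °C, Ar; MeOH/H2O quench; RP-18 HPLC (0.1% HCO2H)
Reagents that add atoms: none
Why: Lewis-acid dealkylation cleaves the two aryl benzyl ethers, the four benzyl esters and both catechol isopropylidene ketals, with pentamethylbenzene trapping the benzyl cations (Friedel–Crafts), under non-basic and non-reducing conditions that leave the C3=C4 alkenes, the C1/C2 centres and the stable axis unchanged.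

**Compound list**
1 | caffeic acid, (E)-3-(3,4-dihydroxyphenyl)prop-2-enoic acid | O=C(O)/C=C/c1ccc(O)c(O)c1 | starting material
2 | 2,3-bis[(3-hydroxy-4-oxocyclohexa-2,5-dien-1-ylidene)methyl]butanedioic acid, the 8–8′-linked bis(quinone methide); transient mixture of stereoisomers, so no stereodescriptors are given | OC(=O)C(C=C1C=CC(=O)C(O)=C1)C(C=C1C=CC(=O)C(O)=C1)C(=O)O | intermediate (not isolated)
3 | rac-(1R,2S)-1-(3,4-dihydroxyphenyl)-6,7-dihydroxy-1,2-dihydronaphthalene-2,3-dicarboxylic acid (trans; racemate, (1R,2S) enantiomer drawn) | O=C(O)C1=Cc2c(cc(O)c(O)c2)[C@@H](c2ccc(O)c(O)c2)[C@@H]1C(=O)O | intermediate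
4 | dibenzyl rac-(1R,2S)-1-(3,4-dihydroxyphenyl)-6,7-dihydroxy-1,2-dihydronaphthalene-2,3-dicarboxylate ((1R,2S) enantiomer drawn) | O=C(OCc1ccccc1)C1=Cc2c(cc(O)c(O)c2)[C@@H](c2ccc(O)c(O)c2)[C@@H]1C(=O)OCc1ccccc1 | intermediate (not isolated)
5 | dibenzyl rac-(1R,2S)-7-(benzyloxy)-1-(3,4-dihydroxyphenyl)-6-hydroxy-1,2-dihydronaphthalene-2,3-dicarboxylate ((1R,2S) enantiomer drawn) | O=C(OCc1ccccc1)C1=Cc2c(cc(OCc3ccccc3)c(O)c2)[C@@H](c2ccc(O)c(O)c2)[C@@H]1C(=O)OCc1ccccc1 | intermediate
6 | dibenzyl rac-(1R,2S)-7-(benzyloxy)-1-(2,2-dimethyl-1,3-benzodioxol-5-yl)-6-hydroxy-1,2-dihydronaphthalene-2,3-dicarboxylate ((1R,2S) enantiomer drawn) | O=C(OCc1ccccc1)C1=Cc2c(cc(OCc3ccccc3)c(O)c2)[C@@H](c2ccc3OC(C)(C)Oc3c2)[C@@H]1C(=O)OCc1ccccc1 | intermediate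
7 | tetrabenzyl (aS,1R,2S,1′S,2′R)-7,7′-bis(benzyloxy)-1,1′-bis(2,2-dimethyl-1,3-benzodioxol-5-yl)-6,6′-dihydroxy-1,1′,2,2′-tetrahydro-[5,5′-binaphthalene]-2,2′,3,3′-tetracarboxylate (axis aS; the SMILES shows the centres only) | O=C(OCc1ccccc1)C1=Cc2c(cc(OCc3ccccc3)c(O)c2-c2c(O)c(OCc3ccccc3)cc3c2C=C(C(=O)OCc2ccccc2)[C@H](C(=O)OCc2ccccc2)[C@H]3c2ccc3OC(C)(C)Oc3c2)[C@@H](c2ccc3OC(C)(C)Oc3c2)[C@@H]1C(=O)OCc1ccccc1 | intermediate
8 | (aS,1R,2S,1′S,2′R)-1,1′-bis(3,4-dihydroxyphenyl)-6,6′,7,7′-tetrahydroxy-1,1′,2,2′-tetrahydro-[5,5′-binaphthalene]-2,2′,3,3′-tetracarboxylic acid (axis aS; the SMILES shows the centres only) | O=C(O)C1=Cc2c(cc(O)c(O)c2-c2c(O)c(O)cc3c2C=C(C(=O)O)[C@H](C(=O)O)[C@H]3c2ccc(O)c(O)c2)[C@@H](c2ccc(O)c(O)c2)[C@@H]1C(=O)O | target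

**Step count**
Total steps: 5. Longest linear sequence: 5.

**Steps most likely to fail, each with a fallback**

Step 1 (oxidative dimerisation of unprotected caffeic acid). Benzodioxane-type 8–O coupling, water or carboxylate trapping of the quinone methide, and over-oxidation of 3 all compete, so the yield will be low; it is run at partial conversion on a large scale because 1 is very cheap. Fallback, setting out from 1 and returning at 3: separate the C–C coupling from the ring closure. Oxidation of 1 with FeCl3 (2.2 equiv) in aqueous acetone lets the carboxyl groups trap the bis(quinone methide), giving the crystalline 8–8′ dilactone rac-4,8-bis(3,4-dihydroxyphenyl)-3,7-dioxabicyclo[3.3.0]octane-2,6-dione F1 (cis-fused, both aryl groups exo). Heating F1 in 2 M HCl/dioxane re-opens one lactone to the benzylic cation, the other catechol ring closes onto it para to its 3-OH, and the second lactone eliminates to the C3=C4 alkene, giving trans-3.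

Step 2 (site-selective 7-O-benzylation). The acidity gap between the 7-OH and the pendant catechol is only about one pK unit, so regioisomeric and over-benzylated ethers are expected. Fallback, setting out from 4 (isolated by stopping step 2 after the carboxyl alkylation at rt) and returning at 5: protect all four phenols and unmask one. Ac2O/pyridine gives the 6,7,3′,4′-tetraacetate of 4 F2. One equivalent of pyrrolidine at 0 °C removes the most electrophilic aryl acetate, the 7-OAc (best leaving group; any acyl migration also leaves the free OH on the more acidic O7), giving the 7-hydroxy 6,3′,4′-triacetate F3. Mitsunobu benzylation (BnOH, PPh3, DIAD) of this single free phenol gives the 7-benzyloxy 6,3′,4′-triacetate F4. Excess pyrrolidine in THF then cleaves the three remaining aryl acetates without touching the benzyl esters, giving 5.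

Step 4 (heterochiral, atroposelective oxidative coupling). Risks are a hindered tetra-ortho biaryl, C–O coupling, oxidative aromatisation of the dihydronaphthalene, incomplete axis control, and a difficult separation of the cross pair from the two homochiral diastereomers. Which catalyst enantiomer gives (aS) must be established on 7 by ECD or X-ray. Fallback, setting out from 6 and returning at 7: replace the oxidative coupling by a cross-coupling. NBS with catalytic i-Pr2NH brominates the only free ortho position of the phenol, giving the 5-bromo derivative of 6 F5. Half of it is converted with B2pin2, PdCl2(dppf) and KOAc into the 5-pinacolboronate of 6 F6. Suzuki–Miyaura coupling of F5 with F6 (Pd(OAc)2, enantiopure sulfonated biaryl phosphine sSPhos, K3PO4, toluene/H2O) joins C5–C5′ with ligand control of the axis, giving 7 after the same separation from the homochiral dimers.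

**Further compounds**
F1 | step 1 | rac-4,8-bis(3,4-dihydroxyphenyl)-3,7-dioxabicyclo[3.3.0]octane-2,6-dione (cis-fused, both aryl groups exo; one enantiomer drawn) | O=C1O[C@@H](c2ccc(O)c(O)c2)[C@@H]2C(=O)O[C@@H](c3ccc(O)c(O)c3)[C@H]12
F2 | step 2 | dibenzyl rac-(1R,2S)-6,7-diacetoxy-1-(3,4-diacetoxyphenyl)-1,2-dihydronaphthalene-2,3-dicarboxylate | O=C(OCc1ccccc1)C1=Cc2c(cc(OC(C)=O)c(OC(C)=O)c2)[C@@H](c2ccc(OC(C)=O)c(OC(C)=O)c2)[C@@H]1C(=O)OCc1ccccc1
F3 | step 2 | dibenzyl rac-(1R,2S)-6-acetoxy-1-(3,4-diacetoxyphenyl)-7-hydroxy-1,2-dihydronaphthalene-2,3-dicarboxylate | O=C(OCc1ccccc1)C1=Cc2c(cc(O)c(OC(C)=O)c2)[C@@H](c2ccc(OC(C)=O)c(OC(C)=O)c2)[C@@H]1C(=O)OCc1ccccc1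
F4 | step 2 | dibenzyl rac-(1R,2S)-6-acetoxy-7-(benzyloxy)-1-(3,4-diacetoxyphenyl)-1,2-dihydronaphthalene-2,3-dicarboxylate | O=C(OCc1ccccc1)C1=Cc2c(cc(OCc3ccccc3)c(OC(C)=O)c2)[C@@H](c2ccc(OC(C)=O)c(OC(C)=O)c2)[C@@H]1C(=O)OCc1ccccc1
F5 | step 4 | dibenzyl rac-(1R,2S)-7-(benzyloxy)-5-bromo-1-(2,2-dimethyl-1,3-benzodioxol-5-yl)-6-hydroxy-1,2-dihydronaphthalene-2,3-dicarboxylate | O=C(OCc1ccccc1)C1=Cc2c(cc(OCc3ccccc3)c(O)c2Br)[C@@H](c2ccc3OC(C)(C)Oc3c2)[C@@H]1C(=O)OCc1ccccc1
F6 | step 4 | dibenzyl rac-(1R,2S)-7-(benzyloxy)-1-(2,2-dimethyl-1,3-benzodioxol-5-yl)-6-hydroxy-5-(4,4,5,5-tetramethyl-1,3,2-dioxaborolan-2-yl)-1,2-dihydronaphthalene-2,3-dicarboxylate | O=C(OCc1ccccc1)C1=Cc2c(cc(OCc3ccccc3)c(O)c2B2OC(C)(C)C(C)(C)O2)[C@@H](c2ccc3OC(C)(C)Oc3c2)[C@@H]1C(=O)OCc1ccccc1
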